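**Impossible share.** Side product cannot exceed 54.4 % of the substrate charged in larch, reckoned at two coupling partners in each side product, one in each intermediate D and none in intermediate A.

all flasks: substrate 0.45 M

| flask | coupling partner | remark | time |
|---|---|---|---|
| Monday's | 0.71 M | run made earlier |  |
| Wednesday's | 1.2 M | run made earlier |  |
| larch | 0.490 M |  | 2.0 h |
| birch | 0.990 M |  | 2.0 h |

| run | time / min | target / % | intermediate D / % | intermediate A / % | side product / % | substrate / % |
|---|---|---|---|---|---|---|
| Monday's | 15.0 | 0.1 | 26.2 | 12.7 | 9.3 | 43.2 |
| Monday's | 40.0 | 0.7 | 38.7 | 9.9 | 33.4 | 15.4 |
| Monday's | 80.0 | 1.3 | 38.6 | 6.2 | 51.1 | 3.5 |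
| Monday's | 120 | 0.9 | 36.4 | 5.8 | 56.7 | 0.8 |
| Wednesday's | 10.0 | 0.7 | 19.6 | 6.8 | 8.9 | 48.5 |
| Wednesday's | 20.0 | 1.8 | 23.7 | 5.3 | 24.0 | 32.7 |
| Wednesday's | 50.0 | 3.4 | 19.1 | 2.5 | 62.3 | 10.2 |
| Wednesday's | 120 | 3.3 | 4.7 | 0.2 | 89.1 | 1.4 |

(standard deviation of a reading: 0.5 percentage points)

* which of these there is most of at the end, counted by the substrate in it, larch (side product / target / intermediate D / intermediate A)
* which of these there is most of at the end, counted by the substrate in it, birch (side product / target / intermediate D / intermediate A)
* amount of the one of these that there is most of at the end, in percent of the substrate charged, larch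
* amount of the one of these that there is most of at the end, in percent of the substrate charged, birch

- the numbers in the tables scatter by 0.5 percentage points (one standard deviation)
- a reading or a percentage of target counts all its forms, free or not

**Partner budget.** The bench rule uses the partner budget, coupling partner charged per substrate charged: 1.09 for larch. Monday's budget is 1.58, and its last readings of intermediate D plus twice side product add to 1.50. Once coupling partner, the limiting reagent, is spent and substrate has gone into the three species, side product exceeds intermediate A by the budget minus one. For larch that gives 8.9 percentage points. Intermediate D then leads larch while intermediate A ends below 27.4 %. The budget does not by itself give larch's intermediate A, so the nearest guide is a reading. After 40.0 min, Monday's intermediate D plus twice side product add to 1.06, near larch's budget, and intermediate D reads 38.7 % against 33.4 % of side product and 9.9 % of intermediate A. That flask is richer in coupling partner and still holds 15.4 % of substrate, so this is an estimate and no bound, but my reckoning takes intermediate D for larch.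

**The border.** Birch has a budget of 2.20, which is 1.10 times the two equivalents side product can take. The rule would demand a difference of 120 %, more than the substrate charged, so it stops there and speed takes over. Birch's charge lies between Monday's and Wednesday's, whose side product reads 56.7 % and 89.1 % after 120 min. I therefore expect side product to lead birch.

**The forecast.** It names intermediate D at 52 % for larch and side product at 83 % for birch, where “D is mostly converted”.

**The result.** Larch gives intermediate D at 51.3 %, and birch gives side product at 82.8 %.

    substrate → intermediate A (k = 0.0510 /min)
    coupling partner + intermediate B ⇌ intermediate C (K = 1.70 /M, k = 0.0150 /M/min)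
    substrate + coupling partner ⇌ intermediate B (K = 0.290 /M, k = 0.0650 /M/min)
    coupling partner + intermediate A → intermediate D (k = 0.390 /M/min)
    intermediate C → target (k = 0.0490 /min)
    coupling partner + intermediate D → side product (k = 0.0880 /M/min)
    coupling partner + target ⇌ idle adduct, settled at all times (K = 1.20 /M)

**Budget again.** In larch, side product exceeds intermediate A by 8.2 points against the reckoned 8.9 points, with target at 0.599 % and coupling partner at 0.29 % of its charge. The neighbouring flask is birch with 0.59 M of coupling partner. Its budget of 1.31 gives a difference of 31 points. That flask ends with 1.1 % of its coupling partner left, side product at 40.5 % and intermediate A at 11.4 %, a difference of 29 points, while intermediate D stands at 46.9 %.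

Readings and results were computed for substances that don't exist; the scatter is artificial.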